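**Assumptions:** The SMILES is taken as definitive: butenolide C5 is (R), the C(CH2OH)=CH alkene is Z (CH2OH cis to the CH2 bearing the lactone), and the C(CH3)=CH alkene is E. Dihydroxyacetone is used as its commercial dimer. The route is a paper design and has not been run.

## Retrosynthetic overview

1. Target 20 comes from bis-trityl ether 19 by acid detritylation; the C5 stereocentre of 19 comes from a proposed enantioselective desilylative γ-protonation of the achiral 2-silyloxyfuran 18.
2. 18 comes from C5–CH2 bond formation between the 5-lithio derivative of silyloxyfuran 17 and the (Z)-allylic bromide 12.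
3. 12 comes from a Still–Gennari olefination of phosphonate 6 with TBSOCH2CHO, which sets the Z-C(CH2OR)=CH unit; 6 comes from homoallylic iodide 4.
4. 4 comes from alkyne 2 by Zr-catalysed carboalumination and ethylene oxide opening, which sets the E-trisubstituted alkene; 2 comes from dihydro-β-ionone.
5. Ring order: the cyclohexene is bought; the butenolide ring is made first on the east piece (15), carried as the aromatic silyloxyfuran, and regenerated as the chiral lactone in the stereodefining step.

## Route

**Step 1**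
Reactants: 1, dihydro-β-ionone [4-(2,6,6-trimethylcyclohex-1-en-1-yl)butan-2-one]
Product: 2, 2-(but-3-yn-1-yl)-1,3,3-trimethylcyclohex-1-ene
Conditions: LDA (1.05 equiv), THF, −78 °C; ClP(O)(OEt)2, −78 °C → rt; LDA (2.3 equiv), −78 °C → rt
Reagents that add atoms: none
Why: Kinetic deprotonation at the methyl group gives the terminal enol diethyl phosphate, which undergoes base-induced elimination to the terminal alkyne (Negishi methyl ketone → alkyne protocol).

**Step 2**
Reactants: 2, 2-(but-3-yn-1-yl)-1,3,3-trimethylcyclohex-1-ene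
Product: 3, (3E)-4-methyl-6-(2,6,6-trimethylcyclohex-1-en-1-yl)hex-3-en-1-ol
Conditions: Me3Al (2 equiv), Cp2ZrCl2 (0.25 equiv), CH2Cl2, rt; remove volatiles; n-BuLi, THF/hexane, −30 °C; ethylene oxide, −30 °C → rt
Reagents that add atoms: trimethylaluminium, C[Al](C)C (adds CH3); ethylene oxide, C1CO1 (adds CH2CH2OH)
Why: Negishi Zr-catalysed syn-carboalumination places CH3 on the internal carbon cis to Al, and the derived alkenylalanate opens the epoxide with retention, so the alkene is E.

**Step 3**
Reactants: 3, (3E)-4-methyl-6-(2,6,6-trimethylcyclohex-1-en-1-yl)hex-3-en-1-ol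
Product: 4, 2-[(3E)-6-iodo-3-methylhex-3-en-1-yl]-1,3,3-trimethylcyclohex-1-ene
Conditions: I2, PPh3, imidazole, CH2Cl2, 0 °C
Reagents that add atoms: iodine, II
Why: Appel-type (Garegg–Samuelsson) iodination is an SN2 displacement at the primary carbon and leaves the alkenes untouched.

**Step 4**
Reactants: 4, the homoallylic iodide; 5, methyl bis(2,2,2-trifluoroethyl)phosphonoacetate
Product: 6, methyl (5E)-2-[bis(2,2,2-trifluoroethoxy)phosphoryl]-6-methyl-8-(2,6,6-trimethylcyclohex-1-en-1-yl)oct-5-enoate (racemic at C2, which is later destroyed)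
Conditions: 5 (1.3 equiv), NaH, DMF, 0 °C; then 4, rt → 45 °C
Reagents that add atoms: none besides reactant 5, COC(=O)CP(=O)(OCC(F)(F)F)OCC(F)(F)F
Why: SN2 C-alkylation of the soft, weakly basic phosphonoacetate anion by a primary iodide, with excess phosphonate to suppress dialkylation.

**Step 5**
Reactants: 6, the α-alkylated phosphonate; 7, (tert-butyldimethylsilyloxy)acetaldehyde
Product: 8, methyl (2Z,5E)-2-[2-(tert-butyldimethylsilyloxy)ethylidene]-6-methyl-8-(2,6,6-trimethylcyclohex-1-en-1-yl)oct-5-enoate (CO2Me cis to CH2OTBS)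
Conditions: KHMDS, 18-crown-6, THF, −78 °C; then 7
Reagents that add atoms: none besides reactant 7, O=CCO[Si](C)(C)C(C)(C)C
Why: Still–Gennari olefination, in which the electron-poor trifluoroethyl phosphonate with a dissociated potassium counter-ion eliminates irreversibly from the kinetic adduct to give the Z-trisubstituted enoate.

**Step 6**
Reactants: 8, the Z-enoate
Product: 9, (2Z,5E)-2-[2-(tert-butyldimethylsilyloxy)ethylidene]-6-methyl-8-(2,6,6-trimethylcyclohex-1-en-1-yl)oct-5-en-1-ol (CH2OH cis to CH2OTBS)
Conditions: DIBAL-H (2.5 equiv), CH2Cl2, −78 °C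
Reagents that add atoms: none
Why: 1,2-Reduction of the enoate to the allylic alcohol does not touch the alkene geometry or the silyl ether.

**Step 7**
Reactants: 9, the allylic alcohol
Product: 10, tert-butyldimethyl{[(2Z,6E)-7-methyl-9-(2,6,6-trimethylcyclohex-1-en-1-yl)-3-(trityloxymethyl)nona-2,6-dien-1-yl]oxy}silane
Conditions: TrCl, Et3N, DMAP (cat.), CH2Cl2, rt
Reagents that add atoms: trityl chloride, ClC(c1ccccc1)(c1ccccc1)c1ccccc1
Why: Tritylation of the primary alcohol installs a fluoride-stable, acid-labile group orthogonal to the TBS ether.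

**Step 8**
Reactants: 10, the trityl/TBS bis-ether
Product: 11, (2Z,6E)-7-methyl-9-(2,6,6-trimethylcyclohex-1-en-1-yl)-3-(trityloxymethyl)nona-2,6-dien-1-ol
Conditions: TBAF, THF, 0 °C
Reagents that add atoms: none
Why: Fluoride cleaves only the Si–O bond, and the trityl ether can neither cleave nor migrate under these conditions.

**Step 9**
Reactants: 11, the allylic alcohol
Product: 12, (2Z,6E)-1-bromo-7-methyl-9-(2,6,6-trimethylcyclohex-1-en-1-yl)-3-(trityloxymethyl)nona-2,6-diene (used at once)
Conditions: MsCl, Et3N, CH2Cl2, −40 °C; LiBr, THF, 0 °C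
Reagents that add atoms: lithium bromide, [Li+].[Br-]
Why: Mesylation followed by SN2 bromide displacement at the primary allylic carbon under cold, non-acidic conditions avoids allylic transposition and E/Z scrambling.

**Step 10**
Reactants: 13, 1,3-dihydroxyacetone (commercial dimer); 14, ethyl (triphenylphosphoranylidene)acetate
Product: 15, 4-(hydroxymethyl)furan-2(5H)-one
Conditions: CH2Cl2, rt, 16 h
Reagents that add atoms: none besides reactant 14, CCOC(=O)C=P(c1ccccc1)(c1ccccc1)c1ccccc1
Why: Wittig olefination of the symmetrical ketone necessarily places one CH2OH cis to the ester, which lactonises spontaneously to form the butenolide ring.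

**Step 11**
Reactants: 15, 4-(hydroxymethyl)furan-2(5H)-one
Product: 16, 4-(trityloxymethyl)furan-2(5H)-one
Conditions: TrCl, pyridine, DMAP (cat.), CH2Cl2, rt
Reagents that add atoms: trityl chloride, ClC(c1ccccc1)(c1ccccc1)c1ccccc1
Why: Primary alcohol tritylation, with trityl chosen over a silyl ether because it cannot undergo 1,4 O→C migration to the adjacent lithiated carbon in step 13.

**Step 12**
Reactants: 16, 4-(trityloxymethyl)furan-2(5H)-one
Product: 17, triisopropyl{[4-(trityloxymethyl)furan-2-yl]oxy}silane
Conditions: Et3N (2 equiv), then TIPSOTf (1.1 equiv), CH2Cl2, 0 °C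
Reagents that add atoms: triisopropylsilyl triflate, CC(C)[Si](OS(=O)(=O)C(F)(F)F)(C(C)C)C(C)C
Why: Soft enolisation (γ-deprotonation) and O-silylation of the butenolide gives the aromatic 2-silyloxyfuran, with excess amine protecting the trityl ether from the silyl triflate.

**Step 13**
Reactants: 17, the silyloxyfuran (1.3 equiv); 12, the (Z)-allylic bromide
Product: 18, triisopropyl({5-[(2Z,6E)-7-methyl-9-(2,6,6-trimethylcyclohex-1-en-1-yl)-3-(trityloxymethyl)nona-2,6-dien-1-yl]-4-(trityloxymethyl)furan-2-yl}oxy)silane
Conditions: s-BuLi, TMEDA, THF, −78 → 0 °C; then 12, −78 °C → 0 °C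
Reagents that add atoms: none besides the two reactants
Why: α-Lithiation at C5 (the most acidic ring C–H, next to the ring oxygen) followed by SN2 alkylation with the primary allylic bromide forms the C5–CH2 bond with retention of the Z-alkene (furyllithium alkylation).

**Step 14**
Reactants: 18, the 4,5-disubstituted 2-silyloxyfuran
Product: 19, (5R)-5-[(2Z,6E)-7-methyl-9-(2,6,6-trimethylcyclohex-1-en-1-yl)-3-(trityloxymethyl)nona-2,6-dien-1-yl]-4-(trityloxymethyl)furan-2(5H)-one
Conditions: 9-O-(9-phenanthryl)cupreidine or 9-O-(9-phenanthryl)cupreine (6′-OH cinchona catalyst of the handedness required for 19, 10 mol %), PhCOF (1.1 equiv), EtOH (1.5 equiv), CH2Cl2, −20 → 0 °C; dilute citric acid work-up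
Reagents that add atoms: none (only H is added)
Why: Proposed new method: catalytic enantioselective desilylative γ-protonation of a fully substituted 2-silyloxyfuran — the amine-catalysed ethanolysis of PhCOF releases HF slowly as the chiral quinuclidinium fluoride, fluoride removes the TIPS group to give a tight ion pair of the furanolate with the protonated catalyst (held by the 6′-OH hydrogen bond), and proton transfer within this pair to one face of C5 sets the (R) centre; any C3-protonated β,γ-isomer is re-enolised by the free quinuclidine and funnelled to the conjugated lactone, whose γ-H is too weakly acidic to be removed by the catalyst, so the ee is kinetic; the closest known reactions are cinchona proton-transfer isomerisation of β,γ- to γ-chiral α,β-butenolides and cinchona/latent-HF enantioselective protonation of silyl enol ethers, neither shown for silyloxyfurans or for β,γ-disubstituted butenolides; the facial sense cannot be predicted with confidence, so the pseudoenantiomer that proves to give (R) is used.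

**Step 15**
Reactants: 19, the (5R)-bis-trityl butenolide
Product: 20, (6Z)-neomanoalide [(5R)-4-(hydroxymethyl)-5-[(2Z,6E)-3-(hydroxymethyl)-7-methyl-9-(2,6,6-trimethylcyclohex-1-en-1-yl)nona-2,6-dien-1-yl]furan-2(5H)-one]
Conditions: CSA (0.3 equiv), MeOH/CH2Cl2 (1:1), 0 °C → rt
Reagents that add atoms: none
Why: SN1 methanolysis of both primary trityl ethers via the trityl cation under mild acid, which cannot epimerise C5 because racemisation requires base-mediated γ-deprotonation.

## Compound list

1 | dihydro-β-ionone | CC(=O)CCC1=C(C)CCCC1(C)C | starting material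
2 | 2-(but-3-yn-1-yl)-1,3,3-trimethylcyclohex-1-ene | C#CCCC1=C(C)CCCC1(C)C | intermediate
3 | (3E)-4-methyl-6-(2,6,6-trimethylcyclohex-1-en-1-yl)hex-3-en-1-ol | OCC/C=C(\C)CCC1=C(C)CCCC1(C)C | intermediate
4 | 2-[(3E)-6-iodo-3-methylhex-3-en-1-yl]-1,3,3-trimethylcyclohex-1-ene | ICC/C=C(\C)CCC1=C(C)CCCC1(C)C | intermediate
5 | methyl bis(2,2,2-trifluoroethyl)phosphonoacetate | COC(=O)CP(=O)(OCC(F)(F)F)OCC(F)(F)F | starting material
6 | methyl (5E)-2-[bis(2,2,2-trifluoroethoxy)phosphoryl]-6-methyl-8-(2,6,6-trimethylcyclohex-1-en-1-yl)oct-5-enoate (racemic) | COC(=O)C(CC/C=C(\C)CCC1=C(C)CCCC1(C)C)P(=O)(OCC(F)(F)F)OCC(F)(F)F | intermediate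
7 | (tert-butyldimethylsilyloxy)acetaldehyde | O=CCO[Si](C)(C)C(C)(C)C | starting material
8 | methyl (2Z,5E)-2-[2-(TBSO)ethylidene]-6-methyl-8-(2,6,6-trimethylcyclohex-1-en-1-yl)oct-5-enoate | COC(=O)/C(CC/C=C(\C)CCC1=C(C)CCCC1(C)C)=C\CO[Si](C)(C)C(C)(C)C | intermediate
9 | (2Z,5E)-2-[2-(TBSO)ethylidene]-6-methyl-8-(2,6,6-trimethylcyclohex-1-en-1-yl)oct-5-en-1-ol | OC/C(CC/C=C(\C)CCC1=C(C)CCCC1(C)C)=C\CO[Si](C)(C)C(C)(C)C | intermediate
10 | trityl ether of 9 (TrOCH2 cis to CH2OTBS) | c1ccccc1C(c2ccccc2)(c3ccccc3)OC/C(CC/C=C(\C)CCC4=C(C)CCCC4(C)C)=C\CO[Si](C)(C)C(C)(C)C | intermediate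
11 | (2Z,6E)-7-methyl-9-(2,6,6-trimethylcyclohex-1-en-1-yl)-3-(trityloxymethyl)nona-2,6-dien-1-ol | c1ccccc1C(c2ccccc2)(c3ccccc3)OC/C(CC/C=C(\C)CCC4=C(C)CCCC4(C)C)=C\CO | intermediate
12 | (2Z,6E)-1-bromo-7-methyl-9-(2,6,6-trimethylcyclohex-1-en-1-yl)-3-(trityloxymethyl)nona-2,6-diene | c1ccccc1C(c2ccccc2)(c3ccccc3)OC/C(CC/C=C(\C)CCC4=C(C)CCCC4(C)C)=C\CBr | intermediate
13 | 1,3-dihydroxyacetone (commercial dimer) | OCC(=O)CO | starting material
14 | ethyl (triphenylphosphoranylidene)acetate | CCOC(=O)C=P(c1ccccc1)(c2ccccc2)c3ccccc3 | starting material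
15 | 4-(hydroxymethyl)furan-2(5H)-one | O=C1OCC(CO)=C1 | intermediate
16 | 4-(trityloxymethyl)furan-2(5H)-one | O=C1OCC(COC(c2ccccc2)(c3ccccc3)c4ccccc4)=C1 | intermediate
17 | triisopropyl{[4-(trityloxymethyl)furan-2-yl]oxy}silane | CC(C)[Si](Oc1cc(COC(c2ccccc2)(c3ccccc3)c4ccccc4)co1)(C(C)C)C(C)C | intermediate
18 | 2-TIPSO-4-(trityloxymethyl)-5-[(2Z,6E)-7-methyl-9-(2,6,6-trimethylcyclohex-1-en-1-yl)-3-(trityloxymethyl)nona-2,6-dien-1-yl]furan | CC(C)[Si](Oc1cc(COC(c2ccccc2)(c3ccccc3)c4ccccc4)c(C/C=C(COC(c5ccccc5)(c6ccccc6)c7ccccc7)/CC/C=C(\C)CCC8=C(C)CCCC8(C)C)o1)(C(C)C)C(C)C | intermediate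
19 | (5R)-5-[(2Z,6E)-7-methyl-9-(2,6,6-trimethylcyclohex-1-en-1-yl)-3-(trityloxymethyl)nona-2,6-dien-1-yl]-4-(trityloxymethyl)furan-2(5H)-one | CC1=C(CC/C(C)=C/CC/C(=C/C[C@H]2OC(=O)C=C2COC(c3ccccc3)(c4ccccc4)c5ccccc5)COC(c6ccccc6)(c7ccccc7)c8ccccc8)C(C)(C)CCC1 | intermediate
20 | (6Z)-neomanoalide | CC1=C(CC/C(C)=C/CC/C(=C/C[C@H]2OC(=O)C=C2CO)CO)C(C)(C)CCC1 | target

## Summary

**Total steps:** 15.
**Longest linear sequence:** 12 (steps 1–9, then 13–15); the east fragment is 3 steps (10–12).

**Three steps most likely to fail**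

1. **Step 14 (proposed new enantioselective γ-protonation).** The risks are low ee from background protonation and incomplete funnelling of the β,γ-isomer.
   Fallback (known chemistry, stereocentre from an auxiliary):
   - alkylate the SAMP or RAMP hydrazone of 2,2-dimethyl-1,3-dioxan-5-one with bromide 12 (Enders alkylation);
   - cleave the hydrazone with aqueous oxalic acid;
   - remove the acetonide and trityl group with acid, then silylate the two primary alcohols;
   - annulate the remaining α-hydroxy ketone with Ph3P=C=C=O (acylation then intramolecular Wittig) to the butenolide, and desilylate with HF·pyridine.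

2. **Step 13 (lithiation and alkylation of the silyloxyfuran).** The risks are incomplete or mis-sited lithiation and SN2′ or Wurtz-type side reactions of the allylic bromide.
   Fallback (introduce the lactone oxygen after the C–C bond):
   - dilithiate 3-furanmethanol (alkoxide-directed C2-lithiation) and alkylate with 12;
   - tritylate the alcohol;
   - lithiate the one remaining α-position, trap with B(OMe)3 and oxidise with H2O2 to the butenolide mixture;
   - convert that mixture to 18 with TIPSOTf/Et3N.

3. **Step 5 (Still–Gennari olefination, together with the alkylation in step 4).** The risks are poor Z:E with the α-branched phosphonate and a low-yielding phosphonate alkylation.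
   Fallback (geometry from trans-hydroalumination instead of olefination):
   - alkylate the dianion of propargyl alcohol with iodide 4;
   - treat with Red-Al then I2 to give the (Z)-3-iodoallylic alcohol;
   - protect as the TBS ether;
   - Stille-couple with Bu3SnCH2OH to reach 9.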